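**Strategy.** Idiadione (chain numbered from C1, the CH2 on the furan ring, to C17) is cut at C8–C9. The only stereocentre, C8, carries a methyl branch and sits at the β-position of the C6 ketone. This marks C6–C8 plus that methyl as methyl (E)-crotonate and C9–C17 as primary Grignard reagent 12, which already holds the (E)-C11=C12 alkene and C14 as a racemic silyl-protected carbinol. One copper/Tol-BINAP-catalysed 1,4-addition joins the halves, makes the C8–C9 bond and sets the stereocentre, leaving C6 as an ester. The furan ring with C1–C5 is added afterwards as an allylbarium reagent to the C6 aldehyde, and both ketones are unveiled last by a double oxidation.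

Key step: step 7

Remark on the sense of induction: the enantiomer of the CuI/Tol-BINAP catalyst is chosen to deliver a primary alkyl group to the β-face of an (E)-enoate that makes C8 (S) when the resident β-substituent is methyl. The sense is to be checked on methyl citronellate made from 4-methylpent-3-enylmagnesium bromide.

Remark on the carbinol centres: C14 (from step 1) and C6 (from step 12) are carried as epimer mixtures because both become ketones in step 14.

Remark on the precursor design: 12 is made as the bromide in Et2O without THF and is the limiting partner. Inexpensive 13 is in excess and 12 is added slowly, so the six-step fragment is not wasted and the uncatalysed 1,2-addition is starved of free Grignard reagent.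

**Step 1**
Reactants: 1 3-methylbutanal; 2 propargyl bromide (3-bromoprop-1-yne)
Product: 4 rac-6-methylhept-1-yn-4-ol, via propa-1,2-dienylzinc bromide 3 (not isolated)
Conditions: Zn dust, THF/sat. aq NH4Cl, 0 °C to rt
Reagents that add atoms: none
Why: Barbier-type zinc propargylation, in which the allenylzinc species adds to the aldehyde through an SE2' transition state to give the homopropargylic alcohol; the carbinol centre (future C14) forms as a racemate, which is immaterial because it ends as a ketone.

**Step 2**
Reactants: 4 rac-6-methylhept-1-yn-4-ol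
Product: 5 rac-tert-butyldimethyl[(6-methylhept-1-yn-4-yl)oxy]silane
Conditions: TBSCl, imidazole, DMF, rt
Reagents that add atoms: tert-butyldimethylsilyl chloride, CC(C)(C)[Si](C)(C)Cl
Why: Standard imidazole-promoted silylation of a secondary alcohol gives an ether that tolerates Me3Al, t-BuLi, magnesium and the organocopper step.

**Step 3**
Reactants: 5 rac-tert-butyldimethyl[(6-methylhept-1-yn-4-yl)oxy]silane
Product: 7 tert-butyl{[(1E)-1-iodo-2,6-dimethylhept-1-en-4-yl]oxy}dimethylsilane, via alkenyldimethylalane 6 (not isolated)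
Conditions: Me3Al (2.5 equiv), Cp2ZrCl2 (0.25 equiv), CH2Cl2, 0 °C to rt; then I2, THF, −30 to 0 °C
Reagents that add atoms: trimethylaluminium, C[Al](C)C; iodine, II
Why: Negishi zirconium-catalysed carboalumination adds methyl and aluminium syn across the terminal alkyne with methyl on the internal carbon, and iodinolysis of the C–Al bond with retention fixes the (E)-C11=C12 geometry.

**Step 4**
Reactants: 7 tert-butyl{[(1E)-1-iodo-2,6-dimethylhept-1-en-4-yl]oxy}dimethylsilane; 8 oxirane
Product: 10 (3E)-6-[(tert-butyldimethylsilyl)oxy]-4,8-dimethylnon-3-en-1-ol, via alkenyllithium 9 (not isolated)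
Conditions: t-BuLi (2.1 equiv), Et2O, −78 °C; then oxirane (excess), −78 °C to rt
Reagents that add atoms: none
Why: Iodine–lithium exchange occurs with retention of alkene geometry and the alkenyllithium opens the strained, unhindered oxirane by SN2 attack, adding C9 and C10.

**Step 5**
Reactants: 10 (3E)-6-[(tert-butyldimethylsilyl)oxy]-4,8-dimethylnon-3-en-1-ol
Product: 11 (3E)-1-bromo-6-[(tert-butyldimethylsilyl)oxy]-4,8-dimethylnon-3-ene
Conditions: CBr4, PPh3, 2,6-lutidine, CH2Cl2, 0 °C
Reagents that add atoms: tetrabromomethane, BrC(Br)(Br)Br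
Why: Appel bromination converts the primary alcohol to the bromide by SN2 displacement of the alkoxyphosphonium ion, with 2,6-lutidine scavenging HBr so that the silyl ether survives.

**Step 6**
Reactants: 11 (3E)-1-bromo-6-[(tert-butyldimethylsilyl)oxy]-4,8-dimethylnon-3-ene
Product: 12 [(3E)-6-[(tert-butyldimethylsilyl)oxy]-4,8-dimethylnon-3-en-1-yl]magnesium bromide (titrated Et2O solution)
Conditions: Mg turnings (I2-activated), Et2O, reflux
Reagents that add atoms: magnesium, [Mg]
Why: Direct magnesium insertion into a primary homoallylic bromide gives a Grignard reagent that does not rearrange, prepared in Et2O because THF erodes selectivity in the following copper-catalysed step.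

**Step 7**
Reactants: 12 [(3E)-6-[(tert-butyldimethylsilyl)oxy]-4,8-dimethylnon-3-en-1-yl]magnesium bromide; 13 methyl (E)-but-2-enoate
Product: 15 methyl (3S,6E)-9-[(tert-butyldimethylsilyl)oxy]-3,7,11-trimethyldodec-6-enoate (C9 epimers), via bromomagnesium ester enolate 14 (not isolated)
Conditions: CuI (3 mol%), Tol-BINAP (4.5 mol%, antipode giving the (3S) product), 13 (1.5 equiv), t-BuOMe, −40 °C, 12 in Et2O added over 2 h; then MeOH, sat. aq NH4Cl
Reagents that add atoms: none
Why: Transmetallation of 12 to the Tol-BINAP-bound monovalent copper halide gives an alkylcopper that forms a π-complex with the enoate; oxidative addition to a trivalent copper β-cuprio enolate and reductive elimination then forge C8–C9 and release magnesium enolate 14, which is protonated on quench. The closest known reaction type is the copper/chiral bisphosphine-catalysed enantioselective 1,4-addition of primary alkylmagnesium bromides to (E)-α,β-unsaturated methyl esters. No ring is closed. C8 is set under catalyst control: the ligand enantiomer shields one β-face of the geometrically pure (E)-enoate, so the alkyl group should be delivered to the face that gives S. The step needs 1,4- over 1,2-chemoselectivity and high facial selectivity; the small β-methyl group of crotonate, the unbranched primary nucleophile whose remote trisubstituted alkene and silyl ether do not bind copper, the weakly coordinating ether solvent and slow addition at −40 °C should secure both. The C14 epimers of 15 are not separated because that centre becomes a ketone.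

**Step 8**
Reactants: 16 furan-3-ylmethanol
Product: 18 3-(chloromethyl)furan, via furan-3-ylmethyl methanesulfonate 17 (not isolated)
Conditions: MsCl, LiCl, 2,4,6-collidine, DMF, 0 °C; used at once as a solution
Reagents that add atoms: lithium chloride, [Li+].[Cl-] (chlorine of 18); methanesulfonyl chloride, CS(=O)(=O)Cl (mesyl group of 17 only)
Why: Collington–Meyers chlorination, in which the mesylate formed in situ is displaced by chloride under non-acidic conditions that the furan tolerates.

**Step 9**
Reactants: 18 3-(chloromethyl)furan; 19 2-methyl-2-vinyloxirane (racemic)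
Product: 21 (2E)-5-(furan-3-yl)-2-methylpent-2-en-1-ol, via (furan-3-ylmethyl)magnesium chloride 20 (not isolated)
Conditions: Mg, THF, 0 °C; then 19, CuI (10 mol%), THF, −40 to −20 °C; sat. aq NH4Cl
Reagents that add atoms: none
Why: Grignard formation followed by copper-catalysed anti-SN2' opening of the vinyl oxirane through its s-trans conformer should deliver the (E)-trisubstituted allylic alcohol with C1–C5 complete; a minor (Z)-isomer, if formed, is removed here on AgNO3-impregnated silica.

**Step 10**
Reactants: 21 (2E)-5-(furan-3-yl)-2-methylpent-2-en-1-ol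
Product: 23 3-[(3E)-5-chloro-4-methylpent-3-en-1-yl]furan, via allylic methanesulfonate 22 (not isolated)
Conditions: MsCl, LiCl, 2,4,6-collidine, DMF, 0 °C
Reagents that add atoms: lithium chloride, [Li+].[Cl-] (chlorine of 23); methanesulfonyl chloride, CS(=O)(=O)Cl (mesyl group of 22 only)
Why: Collington–Meyers chlorination of a primary allylic alcohol proceeds by direct SN2 displacement of the mesylate by chloride without allylic transposition or loss of the (E)-geometry.

**Step 11**
Reactants: 15 methyl (3S,6E)-9-[(tert-butyldimethylsilyl)oxy]-3,7,11-trimethyldodec-6-enoate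
Product: 25 (3S,6E)-9-[(tert-butyldimethylsilyl)oxy]-3,7,11-trimethyldodec-6-enal (C9 epimers), via diisobutylaluminium hemiacetal 24 (not isolated)
Conditions: i-Bu2AlH (1.05 equiv), CH2Cl2, −78 °C; then MeOH, aq potassium sodium tartrate
Reagents that add atoms: none
Why: Partial reduction of a methyl ester with one equivalent of i-Bu2AlH at −78 °C stops at the tetrahedral aluminium hemiacetal, which releases the aldehyde only on work-up; C8 is β to the carbonyl and cannot epimerise.

**Step 12**
Reactants: 25 (3S,6E)-9-[(tert-butyldimethylsilyl)oxy]-3,7,11-trimethyldodec-6-enal; 23 3-[(3E)-5-chloro-4-methylpent-3-en-1-yl]furan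
Product: 27 (3E,8S,11E)-14-[(tert-butyldimethylsilyl)oxy]-1-(furan-3-yl)-4,8,12,16-tetramethylheptadeca-3,11-dien-6-ol (C6 and C14 epimers), via allylbarium chloride 26 (not isolated)
Conditions: Li, biphenyl, THF, rt; BaI2, rt; 23 (1.5 equiv), −78 °C; then 25, −78 °C; sat. aq NH4Cl
Reagents that add atoms: none
Why: α-Selective allylbarium addition, in which the allylbarium chloride formed from activated barium at −78 °C keeps its (E)-geometry and adds to the aldehyde at its unsubstituted α-carbon to form C5–C6; the C6 carbinol forms as an epimeric mixture that is oxidised later.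

**Step 13**
Reactants: 27 (3E,8S,11E)-14-[(tert-butyldimethylsilyl)oxy]-1-(furan-3-yl)-4,8,12,16-tetramethylheptadeca-3,11-dien-6-ol
Product: 28 (3E,8S,11E)-1-(furan-3-yl)-4,8,12,16-tetramethylheptadeca-3,11-diene-6,14-diol (C6 and C14 epimers)
Conditions: Bu4NF, THF, rt
Reagents that add atoms: none
Why: Fluoride-mediated cleavage of the secondary silyl ether is done before the ketones exist, so that basic fluoride cannot isomerise a β,γ-unsaturated ketone.

**Step 14**
Reactants: 28 (3E,8S,11E)-1-(furan-3-yl)-4,8,12,16-tetramethylheptadeca-3,11-diene-6,14-diol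
Product: 29 idiadione, (3E,8S,11E)-1-(furan-3-yl)-4,8,12,16-tetramethylheptadeca-3,11-diene-6,14-dione
Conditions: Dess–Martin periodinane (3 equiv), NaHCO3, CH2Cl2, 0 °C to rt
Reagents that add atoms: none
Why: Dess–Martin oxidation of both secondary alcohols under bicarbonate buffering is neutral and non-enolising, so the two β,γ-unsaturated ketones should form without migration of the alkenes into conjugation, and the furan and C8 are untouched.

**Compound list**

1 | 3-methylbutanal | CC(C)CC=O | starting material
2 | propargyl bromide (3-bromoprop-1-yne) | C#CCBr | starting material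
3 | propa-1,2-dienylzinc bromide (in situ) | C=C=C[Zn]Br | intermediate
4 | rac-6-methylhept-1-yn-4-ol | C#CCC(O)CC(C)C | intermediate
5 | rac-tert-butyldimethyl[(6-methylhept-1-yn-4-yl)oxy]silane | C#CCC(O[Si](C)(C)C(C)(C)C)CC(C)C | intermediate
6 | [(1E)-4-[(tert-butyldimethylsilyl)oxy]-2,6-dimethylhept-1-en-1-yl]dimethylalane (in situ) | C[Al](C)/C=C(\C)CC(O[Si](C)(C)C(C)(C)C)CC(C)C | intermediate
7 | tert-butyl{[(1E)-1-iodo-2,6-dimethylhept-1-en-4-yl]oxy}dimethylsilane (racemic) | I/C=C(\C)CC(O[Si](C)(C)C(C)(C)C)CC(C)C | intermediate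
8 | oxirane | C1CO1 | starting material
9 | [(1E)-4-[(tert-butyldimethylsilyl)oxy]-2,6-dimethylhept-1-en-1-yl]lithium (in situ) | [Li]/C=C(\C)CC(O[Si](C)(C)C(C)(C)C)CC(C)C | intermediate
10 | (3E)-6-[(tert-butyldimethylsilyl)oxy]-4,8-dimethylnon-3-en-1-ol (racemic) | OCC/C=C(\C)CC(O[Si](C)(C)C(C)(C)C)CC(C)C | intermediate
11 | (3E)-1-bromo-6-[(tert-butyldimethylsilyl)oxy]-4,8-dimethylnon-3-ene (racemic) | BrCC/C=C(\C)CC(O[Si](C)(C)C(C)(C)C)CC(C)C | intermediate
12 | [(3E)-6-[(tert-butyldimethylsilyl)oxy]-4,8-dimethylnon-3-en-1-yl]magnesium bromide (silyloxy carbon racemic) | Br[Mg]CC/C=C(\C)CC(O[Si](C)(C)C(C)(C)C)CC(C)C | intermediate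
13 | methyl (E)-but-2-enoate | C/C=C/C(=O)OC | starting material
14 | bromomagnesium enolate of ester 15 (in situ, enolate geometry not assigned) | C/C(=C\CC[C@H](C)C=C(OC)O[Mg]Br)CC(O[Si](C)(C)C(C)(C)C)CC(C)C | intermediate
15 | methyl (3S,6E)-9-[(tert-butyldimethylsilyl)oxy]-3,7,11-trimethyldodec-6-enoate (C9 epimers) | C/C(=C\CC[C@H](C)CC(=O)OC)CC(O[Si](C)(C)C(C)(C)C)CC(C)C | intermediate
16 | furan-3-ylmethanol | OCc1ccoc1 | starting material
17 | furan-3-ylmethyl methanesulfonate (in situ) | CS(=O)(=O)OCc1ccoc1 | intermediate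
18 | 3-(chloromethyl)furan | ClCc1ccoc1 | intermediate
19 | 2-methyl-2-vinyloxirane (racemic) | CC1(CO1)C=C | starting material
20 | (furan-3-ylmethyl)magnesium chloride (in situ) | Cl[Mg]Cc1ccoc1 | intermediate
21 | (2E)-5-(furan-3-yl)-2-methylpent-2-en-1-ol | OC/C(C)=C/CCc1ccoc1 | intermediate
22 | (2E)-5-(furan-3-yl)-2-methylpent-2-en-1-yl methanesulfonate (in situ) | CS(=O)(=O)OC/C(C)=C/CCc1ccoc1 | intermediate
23 | 3-[(3E)-5-chloro-4-methylpent-3-en-1-yl]furan | ClC/C(C)=C/CCc1ccoc1 | intermediate
24 | diisobutylaluminium hemiacetal of aldehyde 25 (in situ) | C/C(=C\CC[C@H](C)CC(OC)O[Al](CC(C)C)CC(C)C)CC(O[Si](C)(C)C(C)(C)C)CC(C)C | intermediate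
25 | (3S,6E)-9-[(tert-butyldimethylsilyl)oxy]-3,7,11-trimethyldodec-6-enal (C9 epimers) | C/C(=C\CC[C@H](C)CC=O)CC(O[Si](C)(C)C(C)(C)C)CC(C)C | intermediate
26 | chloro[(2E)-5-(furan-3-yl)-2-methylpent-2-en-1-yl]barium (in situ) | Cl[Ba]C/C(C)=C/CCc1ccoc1 | intermediate
27 | (3E,8S,11E)-14-[(tert-butyldimethylsilyl)oxy]-1-(furan-3-yl)-4,8,12,16-tetramethylheptadeca-3,11-dien-6-ol (C6 and C14 epimers) | C/C(=C\CC[C@H](C)CC(O)C/C(C)=C/CCc1ccoc1)CC(O[Si](C)(C)C(C)(C)C)CC(C)C | intermediate
28 | (3E,8S,11E)-1-(furan-3-yl)-4,8,12,16-tetramethylheptadeca-3,11-diene-6,14-diol (C6 and C14 epimers) | C/C(=C\CC[C@H](C)CC(O)C/C(C)=C/CCc1ccoc1)CC(O)CC(C)C | intermediate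
29 | idiadione, (3E,8S,11E)-1-(furan-3-yl)-4,8,12,16-tetramethylheptadeca-3,11-diene-6,14-dione | C/C(=C\CC[C@H](C)CC(=O)C/C(C)=C/CCc1ccoc1)CC(=O)CC(C)C | target

**Step count and risk**

Total steps: 14. Longest linear sequence: 11 steps (steps 1–7 and 11–14); the furan branch (steps 8–10) joins at step 12.

Steps most likely to fail:

1. Step 7. What may go wrong: insufficient facial selectivity at C8, or uncatalysed 1,2-addition and enolate–enoate oligomerisation with the unhindered crotonate. Fallback (auxiliary control instead of catalyst control), setting out from 12 and returning at 15: (4S)-4-phenyl-1,3-oxazolidin-2-one would be N-acylated with (E)-but-2-enoyl chloride (Et3N, cat. DMAP, CH2Cl2) to give (4S)-3-[(2E)-but-2-enoyl]-4-phenyl-1,3-oxazolidin-2-one F1. Grignard reagent 12 with CuBr·SMe2 in THF/Me2S at −40 °C should add to the magnesium-chelated syn-s-cis imide on the face anti to the phenyl group, giving (4S)-3-[(3S,6E)-9-[(tert-butyldimethylsilyl)oxy]-3,7,11-trimethyldodec-6-enoyl]-4-phenyl-1,3-oxazolidin-2-one F2. Methanolysis (NaOMe, MeOH, 0 °C) would release the auxiliary and give 15.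

2. Step 12. What may go wrong: erosion of α-regioselectivity or of (E)-geometry if the allylbarium equilibrates before it adds, or Wurtz-type homocoupling while it is generated. Fallback (acyl-anion alkylation instead of carbonyl allylation), setting out from 25 and 23 and returning at 29: thioacetalisation with propane-1,3-dithiol (MgBr2·OEt2, Et2O) would give 2-[(2S,5E)-8-[(tert-butyldimethylsilyl)oxy]-2,6,10-trimethylundec-5-en-1-yl]-1,3-dithiane F3. Deprotonation (n-BuLi, THF, −30 °C) would give the 2-lithio-1,3-dithiane F4. SN2 alkylation with 23, which can occur only at the primary carbon and leaves the alkene geometry untouched, would give 2-[(2E)-5-(furan-3-yl)-2-methylpent-2-en-1-yl]-2-[(2S,5E)-8-[(tert-butyldimethylsilyl)oxy]-2,6,10-trimethylundec-5-en-1-yl]-1,3-dithiane F5. Alkylative hydrolysis (MeI, CaCO3, aqueous MeCN) would unveil (3E,8S,11E)-14-[(tert-butyldimethylsilyl)oxy]-1-(furan-3-yl)-4,8,12,16-tetramethylheptadeca-3,11-dien-6-one F6. Buffered desilylation (Bu4NF, AcOH, THF) would give (3E,8S,11E)-1-(furan-3-yl)-14-hydroxy-4,8,12,16-tetramethylheptadeca-3,11-dien-6-one F7, and a single Dess–Martin oxidation would give 29.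

3. Step 9. What may go wrong: incomplete (E)-selectivity in the SN2' opening, or competing direct SN2 attack at the oxirane. Fallback (geometry set by allylic oxidation instead of by the epoxide opening), setting out from 18 and returning at 21: Grignard reagent 20, made from 18 as before, would be coupled with 1-chloro-3-methylbut-2-ene under Li2CuCl4 catalysis (THF, 0 °C) to give 3-(4-methylpent-3-en-1-yl)furan F8 (perillene). SeO2 (catalytic) with t-BuOOH in CH2Cl2 should oxidise the (E)-methyl group selectively by an ene reaction and [2,3]-sigmatropic shift. NaBH4 would reduce any enal formed, giving 21.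

**Further compounds**

F1 | step 7 | (4S)-3-[(2E)-but-2-enoyl]-4-phenyl-1,3-oxazolidin-2-one | C/C=C/C(=O)N1[C@@H](c2ccccc2)COC1=O
F2 | step 7 | (4S)-3-[(3S,6E)-9-[(tert-butyldimethylsilyl)oxy]-3,7,11-trimethyldodec-6-enoyl]-4-phenyl-1,3-oxazolidin-2-one | C/C(=C\CC[C@H](C)CC(=O)N1[C@@H](c2ccccc2)COC1=O)CC(O[Si](C)(C)C(C)(C)C)CC(C)C
F3 | step 12 | 2-[(2S,5E)-8-[(tert-butyldimethylsilyl)oxy]-2,6,10-trimethylundec-5-en-1-yl]-1,3-dithiane | C/C(=C\CC[C@H](C)CC1SCCCS1)CC(O[Si](C)(C)C(C)(C)C)CC(C)C
F4 | step 12 | 2-lithio derivative of dithiane F3 | C/C(=C\CC[C@H](C)CC1([Li])SCCCS1)CC(O[Si](C)(C)C(C)(C)C)CC(C)C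
F5 | step 12 | 2-[(2E)-5-(furan-3-yl)-2-methylpent-2-en-1-yl]-2-[(2S,5E)-8-[(tert-butyldimethylsilyl)oxy]-2,6,10-trimethylundec-5-en-1-yl]-1,3-dithiane | C/C(=C\CC[C@H](C)CC1(C/C(C)=C/CCc2ccoc2)SCCCS1)CC(O[Si](C)(C)C(C)(C)C)CC(C)C
F6 | step 12 | (3E,8S,11E)-14-[(tert-butyldimethylsilyl)oxy]-1-(furan-3-yl)-4,8,12,16-tetramethylheptadeca-3,11-dien-6-one | C/C(=C\CC[C@H](C)CC(=O)C/C(C)=C/CCc1ccoc1)CC(O[Si](C)(C)C(C)(C)C)CC(C)C
F7 | step 12 | (3E,8S,11E)-1-(furan-3-yl)-14-hydroxy-4,8,12,16-tetramethylheptadeca-3,11-dien-6-one | C/C(=C\CC[C@H](C)CC(=O)C/C(C)=C/CCc1ccoc1)CC(O)CC(C)C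
F8 | step 9 | 3-(4-methylpent-3-en-1-yl)furan (perillene) | CC(C)=CCCc1ccoc1
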